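**Retrosynthetic overview**
- The strategy rests on C12, the fully substituted carbon of furanone ring A (O, C12, C13, C14, C15). It carries the ring oxygen and the C11H2–C10(=O) arm, which is the imprint of Markovnikov oxypalladation of a C11=C12 alkene by the C15 hydroxyl followed by CO insertion; the C11–palladium bond formed has no β-hydrogen.
- Key disconnection, one operation: O–C12, C11–C10 and C10–C9, from an open-chain hydroxy enone allylstannane and CO. Ring A closes first, then the 14-membered carbocycle B (C4–C7, C9–C18).
- The open chain comes from: C6=C7 by Still–Gennari olefination with an α-(stannylmethyl) phosphonate (brings C7, C8, C9 and tin); C13–C14 by methallyl addition; C16–C17 by dithiane anion plus a (S)-glycidyl ether; C4 from carvone by oxidative ring cleavage.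
- Last step: hydrolysis of the C17 dioxolane to the (4R,12R,15S) target with the Z enoate.

Key step: step 18

Remarks on the chemistry:
- Carbons are numbered along the target chain: C1–C3 isopropenyl, C4 methine, C5, C6=C7, C8 ester carbon, C9, C10 ketone, C11, C12 quaternary, C13, C14 ketone, C15 OCH, C16, C17 ketone, C18.
- (S)-Carvone is used because its cleavage gives an aldehyde arm that is turned into C18–C17 and an acid arm that becomes C5–C6; this assignment maps the carvone centre onto 4R.
- The carbinol carbon C14 made in step 11 is carried as a mixture of epimers until step 16 removes it.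
- (S)-4-Methoxybenzyl glycidyl ether, tributyl(iodomethyl)stannane and 2-methylallylmagnesium chloride (THF solution) are assumed to be purchasable.

Step 1
Reactants: 1 (S)-carvone
Product: 2 (1S,4S,6S)-1-methyl-4-(prop-1-en-2-yl)-7-oxabicyclo[4.1.0]heptan-2-one
Conditions: 30% aq H2O2, NaOH (cat.), MeOH, 0 °C
Reagents that add atoms: hydrogen peroxide (OO)
Why: Nucleophilic (Weitz–Scheffer) epoxidation attacks only the electron-poor enone alkene, on the face away from the isopropenyl group, and the two new centres are erased in step 2.

Step 2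
Reactants: 2 carvone epoxide
Product: 5 (3S)-5-oxo-3-(prop-1-en-2-yl)pentanoic acid (in equilibrium with its lactol), via keto diol 3 (not isolated), via diketo aldehyde 4 (not isolated)
Conditions: 1 M aq H2SO4, THF, 25 °C; then NaIO4 (3 equiv), 0 → 25 °C, one pot
Reagents that add atoms: water (O); sodium periodate ([Na+].[O-][I](=O)(=O)=O)
Why: Acid-catalysed hydrolysis opens the epoxide at its CH carbon, and periodate glycol cleavage followed by cleavage of the resulting 1,2-diketone excises the methyl-bearing carbon as acetic acid, leaving an aldehyde arm and an acid arm on the untouched stereocentre.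

Step 3
Reactants: 5 acid aldehyde
Product: 6 (3R)-3-(1,3-dithian-2-ylmethyl)-4-methylpent-4-enoic acid
Conditions: HS(CH2)3SH, BF3·OEt2 (0.3 equiv), CH2Cl2, −20 → 0 °C
Reagents that add atoms: propane-1,3-dithiol (SCCCS)
Why: Lewis acid dithioacetalisation is selective for the aldehyde (free or as lactol) over the carboxylic acid, and brief exposure at low temperature spares the isopropenyl group; the aldehyde carbon becomes C17.

Step 4
Reactants: 6 dithiane acid
Product: 7 (3R)-3-(1,3-dithian-2-ylmethyl)-4-methylpent-4-en-1-ol
Conditions: LiAlH4, THF, 0 → 25 °C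
Reagents that add atoms: none
Why: LiAlH4 reduces the carboxylic acid to the primary alcohol (future C6) and leaves dithiane and alkene untouched.

Step 5
Reactants: 7 dithiane alcohol
Product: 8 tert-butyldimethylsilyl ether of 7
Conditions: TBSCl, imidazole, DMF, 25 °C
Reagents that add atoms: tert-butyldimethylsilyl chloride (CC(C)(C)[Si](C)(C)Cl)
Why: Standard silylation of the primary alcohol removes the only acidic proton before the dithiane is metallated.

Step 6
Reactants: 8 silyl ether dithiane; 9 (S)-4-methoxybenzyl glycidyl ether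
Product: 11 (4R,15S)-15-hydroxy open chain with 6-O-TBS and 14-O-PMB and C17 as 1,3-dithiane, via lithiodithiane 10 (not isolated)
Conditions: t-BuLi, THF/HMPA (10:1), −78 °C; then 9, −78 → −20 °C
Reagents that add atoms: none
Why: The metallated 2-alkyl-1,3-dithiane is an acyl anion equivalent for C17 (Corey–Seebach umpolung) that opens the terminal epoxide at its CH2 carbon by SN2, forming C16–C17; the carbinol carbon is not touched and keeps the glycidyl configuration, which becomes 15S.

Step 7
Reactants: 11 C15 alcohol
Product: 12 (4R,15S)-6,15-bis-O-TBS ether with 14-O-PMB and C17 dithiane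
Conditions: TBSOTf, 2,6-lutidine, CH2Cl2, −78 → 0 °C
Reagents that add atoms: tert-butyldimethylsilyl trifluoromethanesulfonate (CC(C)(C)[Si](C)(C)OS(=O)(=O)C(F)(F)F)
Why: Silyl triflate silylation of the hindered secondary alcohol masks C15–OH through the base and oxidation steps ahead.

Step 8
Reactants: 12 bis-silyl ether dithiane
Product: 13 (4R,15S)-6,15-bis-O-TBS ether with 14-O-PMB and C17 as 1,3-dioxolane
Conditions: PhI(OCOCF3)2 (1.5 equiv), ethylene glycol (10 equiv), NaHCO3, MeCN, 0 → 25 °C
Reagents that add atoms: ethane-1,2-diol (OCCO)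
Why: The hypervalent iodine reagent oxidises sulfur, the thionium ion is trapped by the diol and the second sulfur leaves the same way, so the dithiane is exchanged directly for the dioxolane (oxidative transketalisation) before any step that sulfur would spoil.

Step 9
Reactants: 13 dioxolane PMB ether
Product: 14 (4R,15S)-C14 primary alcohol
Conditions: DDQ, CH2Cl2/pH 7 phosphate buffer, 0 °C
Reagents that add atoms: none
Why: DDQ oxidises only the electron-rich benzylic ether (oxidative PMB cleavage); silyl ethers, ketal and alkenes are inert under buffered conditions.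

Step 10
Reactants: 14 primary alcohol
Product: 15 (4R,15S)-C14 aldehyde with 15-O-TBS
Conditions: Dess–Martin periodinane, pyridine, CH2Cl2, 0 → 25 °C
Reagents that add atoms: none
Why: Buffered Dess–Martin oxidation gives the α-silyloxy aldehyde without epimerising conditions, and the aldehyde is used at once to protect the C15 centre.

Step 11
Reactants: 15 aldehyde; 16 2-methylallylmagnesium chloride
Product: 17 (4R,15S)-C14 carbinol carrying the C11–C13 methallyl unit (C14 epimers)
Conditions: THF, −78 °C; aq NH4Cl quench at −78 °C
Reagents that add atoms: none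
Why: Allyl-type Grignard addition to the aldehyde at low temperature forms C13–C14, and its facial selectivity is of no consequence because C14 is oxidised in step 16.

Step 12
Reactants: 17 bis-silyl ether carbinol
Product: 18 (4R,15S)-6,14-diol with 15-O-TBS (C14 epimers)
Conditions: HF·pyridine, pyridine, THF, 0 °C
Reagents that add atoms: none
Why: Buffered HF·pyridine cleaves the unhindered primary silyl ether much faster than the secondary one flanked by two branches (selective desilylation).

Step 13
Reactants: 18 diol
Product: 19 (4R,15S)-C6 aldehyde with free 14-OH and 15-O-TBS (C14 epimers)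
Conditions: TEMPO (0.1 equiv), PhI(OAc)2, CH2Cl2, 25 °C
Reagents that add atoms: none
Why: The oxoammonium oxidant generated from TEMPO and PhI(OAc)2 is selective for the primary alcohol over the hindered secondary C14 carbinol and stops at the aldehyde.

Step 14
Reactants: 20 methyl bis(2,2,2-trifluoroethyl)phosphonoacetate; 21 tributyl(iodomethyl)stannane
Product: 23 methyl 2-[bis(2,2,2-trifluoroethoxy)phosphoryl]-3-(tributylstannyl)propanoate (racemic), via sodium phosphonate 22 (not isolated)
Conditions: NaH, THF/DMF, 0 °C; then 21, 25 → 50 °C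
Reagents that add atoms: none
Why: C-alkylation of the stabilised phosphonoacetate anion with the reactive α-stannyl iodide (SN2) puts C9 and its tin on the future C7, which an olefination with the plain phosphonoacetate could not provide.

Step 15
Reactants: 19 hydroxy aldehyde; 23 stannyl phosphonate
Product: 25 (4R,15S)-allylstannane enoate with C5 cis to CO2Me and free 14-OH and 15-O-TBS (C14 epimers), via potassium phosphonate 24 (not isolated)
Conditions: 23 (1.5 equiv), KN(SiMe3)2 (1.4 equiv), 18-crown-6, THF, −78 °C; then 19, −78 °C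
Reagents that add atoms: none
Why: Still–Gennari olefination: the electron-poor bis(trifluoroethyl) phosphonate under dissociating conditions eliminates from the kinetic adduct and places the ester cis to the C5 chain, giving the trisubstituted enoate of the target geometry with the allylstannane in place, and the weakly basic phosphonate anion (kept in slight excess over the amide base) tolerates the free C14 hydroxyl.

Step 16
Reactants: 25 stannane carbinol
Product: 26 (4R,15S)-C14 ketone (β,γ-unsaturated) with 15-O-TBS
Conditions: Dess–Martin periodinane, pyridine, CH2Cl2, 0 °C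
Reagents that add atoms: none
Why: Buffered Dess–Martin oxidation converts the homoallylic carbinol into the β,γ-unsaturated ketone without acid or base strong enough to move the alkene into conjugation or to cleave the electron-poor allylstannane.

Step 17
Reactants: 26 silyloxy ketone
Product: 27 (4R,15S)-15-hydroxy-14-oxo open chain with C9–SnBu3 and C11=C12 alkene and C17 dioxolane
Conditions: Et3N·3HF, MeCN, 25 °C
Reagents that add atoms: none
Why: The α-keto silyl ether is cleaved by the nearly neutral amine–HF complex, which is mild enough for the β,γ-enone, the dioxolane and the allylstannane (fluoride desilylation); 27 is used directly.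

Step 18
Reactants: 27 hydroxy enone allylstannane; 28 carbon monoxide
Product: 31 (4R,12R,15S)-macrocyclic furanone with C17 as 1,3-dioxolane, via alkylpalladium chloride 29 (not isolated), via acylpalladium chloride 30 (not isolated)
Conditions: PdCl2(MeCN)2 (0.2 equiv), p-benzoquinone (2 equiv), CO (1 atm), THF, 25 °C, slow addition of 27 (final 0.002 M)
Reagents that add atoms: none
Why: Proposed new method: divalent palladium, held by the C15 hydroxyl and the C14 carbonyl, activates the C11=C12 alkene, the hydroxyl adds to the substituted carbon C12 and leaves a C11–palladium bond whose only β-carbon is the quaternary C12, so β-hydride elimination is impossible and CO inserts to give acylpalladium 30; intramolecular tin-to-palladium allyl transfer and reductive elimination at the unsubstituted allyl terminus C9 then form C9–C10 and release zerovalent palladium, which benzoquinone returns to divalent palladium. The closest known reaction types are the intramolecular alkoxypalladation–alkoxycarbonylation of hydroxy alkenes to 2-(acylmethyl)tetrahydrofurans and the acylpalladium–allylstannane (Stille) ketone synthesis including carbonylative Stille macrocyclisation, so each elementary step is known and only their union in one catalytic cycle is not. Ring A closes by 5-exo-trig oxypalladation and the 14-membered ring B by reductive elimination from a cyclic acyl(allyl)palladium species under high dilution. The new stereocentre C12 is controlled by the fixed C15 centre, because oxypalladation is reversible and only the epimer with the C11 acylpalladium arm cis to the C16 arm can reach the stannane, so that epimer is drained into product (12R). The step needs reaction at this alkene and not at the isopropenyl or enoate alkene or directly at tin (secured by the chelating α-hydroxy ketone, the absence of any other hydroxyl within reach and the electron-poor 2-carbomethoxy allylstannane), coupling at C9 and not C6 (C6 is substituted and would give a strained 12-membered ring), and retention of the enoate geometry (C5 sits syn in the η3-allyl form, the favoured arrangement, so η1–η3 equilibration returns the same alkene).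

Step 19
Reactants: 31 macrocyclic dioxolane
Product: 32 target CNP0163183.1, (4R,12R,15S) with Z enoate
Conditions: PPTS (0.2 equiv), acetone/H2O (9:1), 40 °C
Reagents that add atoms: water (O)
Why: Mild acid-catalysed hydrolysis of the ketal frees the C17 ketone at an acidity that should not move the C6=C7 alkene or open the β-alkoxy ketone.

**Compound list**
1 | (S)-carvone | CC1=CC[C@@H](CC1=O)C(C)=C | starting material
2 | (1S,4S,6S)-1-methyl-4-(prop-1-en-2-yl)-7-oxabicyclo[4.1.0]heptan-2-one | C[C@]12O[C@H]1C[C@H](C(C)=C)CC2=O | intermediate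
3 | (2S,3R,5S)-2,3-dihydroxy-2-methyl-5-(prop-1-en-2-yl)cyclohexan-1-one (keto diol, not isolated) | C[C@]1(O)[C@H](O)C[C@H](C(C)=C)CC1=O | intermediate
4 | (3S)-5,6-dioxo-3-(prop-1-en-2-yl)heptanal (diketo aldehyde, not isolated) | CC(=O)C(=O)C[C@H](CC=O)C(C)=C | intermediate
5 | (3S)-5-oxo-3-(prop-1-en-2-yl)pentanoic acid | O=CC[C@@H](CC(=O)O)C(C)=C | intermediate
6 | (3R)-3-(1,3-dithian-2-ylmethyl)-4-methylpent-4-enoic acid | S1CCCSC1C[C@@H](CC(=O)O)C(C)=C | intermediate
7 | (3R)-3-(1,3-dithian-2-ylmethyl)-4-methylpent-4-en-1-ol | S1CCCSC1C[C@@H](CCO)C(C)=C | intermediate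
8 | tert-butyl{[(3R)-3-(1,3-dithian-2-ylmethyl)-4-methylpent-4-en-1-yl]oxy}dimethylsilane | S1CCCSC1C[C@@H](CCO[Si](C)(C)C(C)(C)C)C(C)=C | intermediate
9 | (S)-4-methoxybenzyl glycidyl ether | COc1ccc(COC[C@@H]2CO2)cc1 | starting material
10 | 2-lithio-1,3-dithiane derived from 8 (not isolated) | [Li]C1(SCCCS1)C[C@@H](CCO[Si](C)(C)C(C)(C)C)C(C)=C | intermediate
11 | (4R,15S)-15-hydroxy chain: C4 bears isopropenyl, CH2CH2OTBS (C5–C6) and CH2 (C18) to the dithiane carbon C17, which carries CH2–CH(OH)–CH2OPMB (C16–C14) | C=C(C)[C@H](CCO[Si](C)(C)C(C)(C)C)CC1(SCCCS1)C[C@H](O)COCc1ccc(OC)cc1 | intermediate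
12 | 15-O-TBS ether of 11, (4R,15S) | C=C(C)[C@H](CCO[Si](C)(C)C(C)(C)C)CC1(SCCCS1)C[C@H](O[Si](C)(C)C(C)(C)C)COCc1ccc(OC)cc1 | intermediate
13 | C17 1,3-dioxolane analogue of 12, (4R,15S) | C=C(C)[C@H](CCO[Si](C)(C)C(C)(C)C)CC1(OCCO1)C[C@H](O[Si](C)(C)C(C)(C)C)COCc1ccc(OC)cc1 | intermediate
14 | C14 primary alcohol (PMB removed from 13), (4R,15S) | C=C(C)[C@H](CCO[Si](C)(C)C(C)(C)C)CC1(OCCO1)C[C@H](O[Si](C)(C)C(C)(C)C)CO | intermediate
15 | C14 aldehyde, (4R,15S) | C=C(C)[C@H](CCO[Si](C)(C)C(C)(C)C)CC1(OCCO1)C[C@H](O[Si](C)(C)C(C)(C)C)C=O | intermediate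
16 | 2-methylallylmagnesium chloride | CC(=C)C[Mg]Cl | starting material
17 | C14 carbinol with methallyl unit C11–C13, 6,15-bis-O-TBS, (4R,15S), C14 epimers | C=C(C)[C@H](CCO[Si](C)(C)C(C)(C)C)CC1(OCCO1)C[C@H](O[Si](C)(C)C(C)(C)C)C(O)CC(C)=C | intermediate
18 | 6,14-diol with 15-O-TBS, (4R,15S), C14 epimers | C=C(C)[C@H](CCO)CC1(OCCO1)C[C@H](O[Si](C)(C)C(C)(C)C)C(O)CC(C)=C | intermediate
19 | C6 aldehyde with 14-OH and 15-O-TBS, (4R,15S), C14 epimers | C=C(C)[C@H](CC=O)CC1(OCCO1)C[C@H](O[Si](C)(C)C(C)(C)C)C(O)CC(C)=C | intermediate
20 | methyl bis(2,2,2-trifluoroethyl)phosphonoacetate | COC(=O)CP(=O)(OCC(F)(F)F)OCC(F)(F)F | starting material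
21 | tributyl(iodomethyl)stannane | CCCC[Sn](CCCC)(CCCC)CI | starting material
22 | sodium salt of 20 (not isolated) | [Na+].COC(=O)[CH-]P(=O)(OCC(F)(F)F)OCC(F)(F)F | intermediate
23 | methyl 2-[bis(2,2,2-trifluoroethoxy)phosphoryl]-3-(tributylstannyl)propanoate (racemic) | COC(=O)C(C[Sn](CCCC)(CCCC)CCCC)P(=O)(OCC(F)(F)F)OCC(F)(F)F | intermediate
24 | potassium salt of 23 (not isolated) | [K+].COC(=O)[C-](C[Sn](CCCC)(CCCC)CCCC)P(=O)(OCC(F)(F)F)OCC(F)(F)F | intermediate
25 | allylstannane enoate (C5 cis to CO2Me; E by CIP because of tin), 14-OH, 15-O-TBS, (4R,15S), C14 epimers | C=C(C)[C@H](C/C=C(\C(=O)OC)C[Sn](CCCC)(CCCC)CCCC)CC1(OCCO1)C[C@H](O[Si](C)(C)C(C)(C)C)C(O)CC(C)=C | intermediate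
26 | C14 ketone of 25 with 15-O-TBS, (4R,15S) | C=C(C)[C@H](C/C=C(\C(=O)OC)C[Sn](CCCC)(CCCC)CCCC)CC1(OCCO1)C[C@H](O[Si](C)(C)C(C)(C)C)C(=O)CC(C)=C | intermediate
27 | open-chain hydroxy enone allylstannane with C17 dioxolane, (4R,15S) | C=C(C)[C@H](C/C=C(\C(=O)OC)C[Sn](CCCC)(CCCC)CCCC)CC1(OCCO1)C[C@H](O)C(=O)CC(C)=C | intermediate
28 | carbon monoxide | [C-]#[O+] | starting material
29 | furanone with C11–PdCl, C11 cis to C16 (not isolated) | C=C(C)[C@H](C/C=C(\C(=O)OC)C[Sn](CCCC)(CCCC)CCCC)CC1(OCCO1)C[C@@H]2O[C@](C)(C[Pd]Cl)CC2=O | intermediate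
30 | furanone with C10 acyl–PdCl, C11 cis to C16 (not isolated) | C=C(C)[C@H](C/C=C(\C(=O)OC)C[Sn](CCCC)(CCCC)CCCC)CC1(OCCO1)C[C@@H]2O[C@](C)(CC(=O)[Pd]Cl)CC2=O | intermediate
31 | (4R,12R,15S)-macrocyclic furanone, C17 as 1,3-dioxolane, Z enoate | C=C(C)[C@@H]1C/C=C(\C(=O)OC)CC(=O)C[C@]2(C)CC(=O)[C@H](CC3(OCCO3)C1)O2 | intermediate
32 | CNP0163183.1, (4R,12R,15S), Z enoate | C=C(C)[C@@H]1C/C=C(\C(=O)OC)CC(=O)C[C@]2(C)CC(=O)[C@H](CC(=O)C1)O2 | target

**Step count**
- Total: 19 steps.
- Longest linear sequence: 18 steps (steps 1–13 and 15–19); step 14 is a one-step side branch.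

**Steps most likely to fail**

Step 18 (proposed new method). What may go wrong:
- direct tin-to-palladium allyl transfer onto divalent palladium before oxypalladation;
- migration of the C11=C12 alkene into conjugation, followed by palladium-free oxa-Michael closure;
- capture of the acylpalladium by hydroquinone;
- oligomerisation in place of ring closure.

The fallback forms the same three bonds stepwise by known reactions; it sets out from 19 and comes back at 31. Dess–Martin oxidation of 19 should give keto aldehyde F1, and Et3N·3HF should free the C15 hydroxyl to give hydroxy keto aldehyde F2. Intramolecular alkoxypalladation–alkoxycarbonylation (PdCl2(MeCN)2 cat., CuCl2, CO, 2-(trimethylsilyl)ethanol, THF) should close ring A and deliver C10 as the 2-(trimethylsilyl)ethyl ester F3; the epimer with C11 cis to C16 would be carried on after separation. Olefination of the C6 aldehyde with 24 as in step 15 should give stannane ester F4. Fluoride (tris(dimethylamino)sulfonium difluorotrimethylsilicate, DMF) should unmask acid F5, and 1-chloro-N,N,2-trimethylpropenylamine should convert it into acid chloride F6. Intramolecular Stille acylation of the allylstannane (Pd2(dba)3, tri(2-furyl)phosphine, toluene, high dilution) should then close ring B to 31.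

Step 15. What may go wrong: slow addition or eroded geometric selectivity because of the bulky α-(stannylmethyl) group, or loss of tin from the reagent. The fallback sets out from 19 and comes back at 25. Bromination of 20 (NaH, then N-bromosuccinimide) should give bromo phosphonate F7, and its olefination with 19 under the step 15 conditions should give the (E)-α-bromo enoate F8 with the ester cis to C5. Stille coupling with (tributylstannyl)methanol (Pd(PPh3)4, dioxane, 90 °C) should replace bromine with retention and give the (Z)-2-(hydroxymethyl) enoate F9. Selective acetylation of the primary allylic hydroxyl (AcCl, 2,4,6-collidine, CH2Cl2, −78 °C) should give allylic acetate F10. Palladium-catalysed stannylation ((Bu3Sn)2, Pd2(dba)3, LiCl, DMF) through the π-allyl complex should place tin on the unsubstituted terminus C9 and return 25.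

Step 8. What may go wrong: over-oxidation of the electron-rich PMB ring or of an alkene, or interception of the oxocarbenium ion by water so that the free ketone forms in place of the ketal. The fallback sets out from 12 and comes back at 13. Alkylative hydrolysis without an oxidant (MeI, CaCO3, MeCN/H2O, 45 °C) should give ketone F11, and silyl-transfer ketalisation (1,2-bis(trimethylsilyloxy)ethane, TMSOTf cat., CH2Cl2, −78 °C) should return 13.

**Further compounds**
F1 | step 18 | keto aldehyde: C6 aldehyde, C14 ketone, 15-O-TBS, (4R,15S) | C=C(C)[C@H](CC=O)CC1(OCCO1)C[C@H](O[Si](C)(C)C(C)(C)C)C(=O)CC(C)=C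
F2 | step 18 | hydroxy keto aldehyde: C6 aldehyde, C14 ketone, 15-OH, (4R,15S) | C=C(C)[C@H](CC=O)CC1(OCCO1)C[C@H](O)C(=O)CC(C)=C
F3 | step 18 | furanone with C10 2-(trimethylsilyl)ethyl ester and C6 aldehyde, C11 cis to C16 | C=C(C)[C@H](CC=O)CC1(OCCO1)C[C@@H]2O[C@](C)(CC(=O)OCC[Si](C)(C)C)CC2=O
F4 | step 18 | furanone 2-(trimethylsilyl)ethyl ester with allylstannane enoate | C=C(C)[C@H](C/C=C(\C(=O)OC)C[Sn](CCCC)(CCCC)CCCC)CC1(OCCO1)C[C@@H]2O[C@](C)(CC(=O)OCC[Si](C)(C)C)CC2=O
F5 | step 18 | furanone C10 carboxylic acid with allylstannane enoate | C=C(C)[C@H](C/C=C(\C(=O)OC)C[Sn](CCCC)(CCCC)CCCC)CC1(OCCO1)C[C@@H]2O[C@](C)(CC(=O)O)CC2=O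
F6 | step 18 | furanone C10 acid chloride with allylstannane enoate | C=C(C)[C@H](C/C=C(\C(=O)OC)C[Sn](CCCC)(CCCC)CCCC)CC1(OCCO1)C[C@@H]2O[C@](C)(CC(=O)Cl)CC2=O
F7 | step 15 | methyl bromo[bis(2,2,2-trifluoroethoxy)phosphoryl]acetate (racemic) | COC(=O)C(Br)P(=O)(OCC(F)(F)F)OCC(F)(F)F
F8 | step 15 | (E)-α-bromo enoate, ester cis to C5, 14-OH, 15-O-TBS, C14 epimers | C=C(C)[C@H](C/C=C(\C(=O)OC)Br)CC1(OCCO1)C[C@H](O[Si](C)(C)C(C)(C)C)C(O)CC(C)=C
F9 | step 15 | (Z)-2-(hydroxymethyl) enoate, 14-OH, 15-O-TBS, C14 epimers | C=C(C)[C@H](C/C=C(\C(=O)OC)CO)CC1(OCCO1)C[C@H](O[Si](C)(C)C(C)(C)C)C(O)CC(C)=C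
F10 | step 15 | C9 allylic acetate of F9 | C=C(C)[C@H](C/C=C(\C(=O)OC)COC(C)=O)CC1(OCCO1)C[C@H](O[Si](C)(C)C(C)(C)C)C(O)CC(C)=C
F11 | step 8 | C17 ketone with 6,15-bis-O-TBS and 14-O-PMB, (4R,15S) | C=C(C)[C@H](CCO[Si](C)(C)C(C)(C)C)CC(=O)C[C@H](O[Si](C)(C)C(C)(C)C)COCc1ccc(OC)cc1
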